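## Retrosynthetic overview

- 30 ⇐ 29 ⇐ 28 ⇐ ketal ester 27 ⇐ hydroperoxide 25: a Criegee rearrangement inserts the ether oxygen into the C5–C10 ring-fusion bond of a decalin. The seven-membered enone ring (O, C10, C1, C2, C3, C4, C5) and the oxepane (O, C5–C10) both grow out of six-membered carbocycles.
- Enabling feature: the ether oxygen sits between the quaternary, methyl-bearing, allylic C10 (an excellent migrating group) and C5, and C5 has the exocyclic C4=C15 methylene as neighbour. This is the imprint of a singlet-oxygen ene reaction on a C4(CH3)=C5 alkene (25 ⇐ 24).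
- 24 ⇐ santonin-type dienone lactone 22 ⇐ dienone ketone 9, by ring-B work: C7 alkylation, C8 reduction, α-methylenation, angeloylation, C6 hydroxylation, lactonisation.
- 9 ⇐ asymmetric Robinson annulation of ketal ketone 1 with ethyl vinyl ketone 3 (chiral imine of 2), then dehydrogenation.
- Ring order: ring B (bought) → ring A → γ-lactone → both seven-membered oxa-rings at once by oxygen insertion.

Key step: step 13

Remark: carbons are numbered as in eudesmane/germacrane sesquiterpenes (C14 = methyl on C10, C15 = carbon on C4, C11–C13 = lactone side chain); α/β refer to the usual drawing with the C10 methyl β. Ketone 1 is taken as a catalogue compound (otherwise one α-methylation of 1,4-cyclohexanedione monoethylene acetal).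

## Route

Step 1
Reactants: 1 7-methyl-1,4-dioxaspiro[4.5]decan-8-one (racemic); 2 (R)-1-phenylethylamine; 3 pent-1-en-3-one
Product: 6 (R)-7-methyl-7-(3-oxopentyl)-1,4-dioxaspiro[4.5]decan-8-one, via imine 4 (not isolated), via Michael adduct imine 5 (not isolated)
Conditions: 2, toluene, reflux, Dean–Stark; then 3, THF, 40 °C; then 10% aq AcOH, rt
Reagents that add atoms: water (O)
Why: Asymmetric Michael addition of a chiral imine: the more substituted secondary enamine tautomer of 4 adds to the enone on the face anti to the phenyl group of the auxiliary (aza-ene-like transition state), which should set the quaternary C10 with the methyl β, and mild hydrolysis frees the 1,5-diketone with the ketal intact.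

Step 2
Reactants: 6 (R)-7-methyl-7-(3-oxopentyl)-1,4-dioxaspiro[4.5]decan-8-one
Product: 8 (R)-1,4a-dimethyl-4,4a,7,8-tetrahydronaphthalene-2,6(3H,5H)-dione, via enone ketal 7 (not isolated)
Conditions: NaOMe (0.2 equiv), MeOH, 60 °C; then 2 M HCl, THF, rt
Reagents that add atoms: water (O)
Why: Robinson-type intramolecular aldol condensation of the ethyl ketone onto the ring ketone closes ring A as the 4-methyl-Δ4-3-ketone, and aqueous acid then unmasks the C8 ketone without touching C10.

Step 3
Reactants: 8 (R)-1,4a-dimethyl-4,4a,7,8-tetrahydronaphthalene-2,6(3H,5H)-dione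
Product: 9 (S)-1,4a-dimethyl-7,8-dihydronaphthalene-2,6(4aH,5H)-dione
Conditions: DDQ, 1,4-dioxane, reflux
Reagents that add atoms: none
Why: DDQ dehydrogenation of a Δ4-3-ketone under neutral conditions runs through the Δ2,4-dienol and should give the cross-conjugated 1,4-dien-3-one while the saturated C8 ketone stays inert; the dienone has no α-hydrogen, which makes the next enolisation regioselective.

Step 4
Reactants: 9 (S)-1,4a-dimethyl-7,8-dihydronaphthalene-2,6(4aH,5H)-dione; 10 tert-butyl bromoacetate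
Product: 11 tert-butyl (7αH)-3,8-dioxo-13-noreudesma-1,4-dien-12-oate
Conditions: LiN(i-Pr)2, THF, −78 °C; 10, DMPU, −78 to −20 °C; then cat. DBU, CH2Cl2, rt
Reagents that add atoms: none
Why: Kinetic deprotonation of the only enolisable ketone should occur at C7 rather than at the neopentyl C9, SN2 alkylation of the enolate installs C11–C12, and base equilibration leaves the side chain equatorial (7β, cis to the C10 methyl).

Step 5
Reactants: 11 tert-butyl (7αH)-3,8-dioxo-13-noreudesma-1,4-dien-12-oate
Product: 12 tert-butyl (7αH)-8β-hydroxy-3-oxo-13-noreudesma-1,4-dien-12-oate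
Conditions: LiAlH(O-t-Bu)3, THF, −40 to 0 °C
Reagents that add atoms: none
Why: The bulky alkoxyaluminium hydride reduces a saturated ketone in preference to a cross-conjugated dienone or an ester and should attack from the α-face, away from the syn-axial C10 methyl, to give the axial 8β-alcohol.

Step 6
Reactants: 12 tert-butyl (7αH)-8β-hydroxy-3-oxo-13-noreudesma-1,4-dien-12-oate
Product: 15 tert-butyl (7αH)-8β-hydroxy-3-oxoeudesma-1,4,11(13)-trien-12-oate, via Mannich base 13 (not isolated), via trimethylammonium iodide 14 (not isolated)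
Conditions: LiN(i-Pr)2 (2.2 equiv), THF, −78 °C; CH2=NMe2+ I−, −78 to −20 °C; then MeI, MeOH, rt; then NaHCO3, EtOAc/H2O, rt
Reagents that add atoms: N,N-dimethylmethyleneiminium iodide, Eschenmoser's salt (C=[N+](C)C.[I-])
Why: Mannich reaction of the ester enolate (the alkoxide rides along as its lithium salt, the dienone has no α-hydrogen) followed by quaternisation and elimination is the standard α-methylenation, and the tert-butyl ester should keep the cis alkoxide from lactonising at low temperature.

Step 7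
Reactants: 15 tert-butyl (7αH)-8β-hydroxy-3-oxoeudesma-1,4,11(13)-trien-12-oate; 16 angelic acid
Product: 18 tert-butyl (7αH)-8β-angeloyloxy-3-oxoeudesma-1,4,11(13)-trien-12-oate, via mixed anhydride 17 (not isolated)
Conditions: 16, 2,4,6-Cl3C6H2COCl, Et3N, toluene, rt; then 15, DMAP, 80 °C
Reagents that add atoms: none
Why: Yamaguchi esterification through the mixed anhydride acylates the hindered axial alcohol with retention at C8 and is the usual way to install an angelate without Z-to-E isomerisation.

Step 8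
Reactants: 18 tert-butyl (7αH)-8β-angeloyloxy-3-oxoeudesma-1,4,11(13)-trien-12-oate
Product: 20 tert-butyl (7αH)-8β-angeloyloxy-6α-hydroxy-3-oxoeudesma-1,4,11(13)-trien-12-oate, via trienol silyl ether 19 (not isolated)
Conditions: TBSOTf, Et3N, CH2Cl2, 0 °C; then mCPBA, CH2Cl2, −20 °C; aqueous work-up
Reagents that add atoms: mCPBA (O=C(OO)c1cccc(Cl)c1)
Why: Soft enolisation through C6–H gives the 3-silyloxy-1,3,5-triene, which the peracid oxidises at its electron-rich terminal C5=C6 bond (vinylogous Rubottom oxidation); attack is expected from the α-face because the β-face of C6 is flanked by the syn-axial C10 methyl and 8β-acyloxy group, giving the equatorial 6α-alcohol.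

Step 9
Reactants: 20 tert-butyl (7αH)-8β-angeloyloxy-6α-hydroxy-3-oxoeudesma-1,4,11(13)-trien-12-oate
Product: 22 8β-angeloyloxy-3-oxoeudesma-1,4,11(13)-trien-12,6α-olide, via hydroxy acid 21 (not isolated)
Conditions: CF3CO2H/CH2Cl2 (1:4), 0 °C to rt
Reagents that add atoms: none
Why: Acid cleaves the tert-butyl ester and the γ-hydroxy acrylic acid should lactonise at once with retention at C6, as santoninic acid closes to santonin, giving the trans-fused α-methylene lactone.

Step 10
Reactants: 22 8β-angeloyloxy-3-oxoeudesma-1,4,11(13)-trien-12,6α-olide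
Product: 23 8β-angeloyloxy-3β-hydroxyeudesma-1,4,11(13)-trien-12,6α-olide
Conditions: NaBH4, CeCl3·7H2O, MeOH, −78 °C
Reagents that add atoms: none
Why: Luche reduction gives 1,2-reduction of the dienone without touching the α-methylene lactone or the esters; hydride should enter anti to the C10 methyl (3β-alcohol), and the C3 epimer is equally usable because this centre is oxidised again in step 16.

Step 11
Reactants: 23 8β-angeloyloxy-3β-hydroxyeudesma-1,4,11(13)-trien-12,6α-olide
Product: 24 8β-angeloyloxy-3β-(tert-butyldimethylsilyloxy)eudesma-1,4,11(13)-trien-12,6α-olide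
Conditions: TBSCl, imidazole, DMF, 0 °C to rt
Reagents that add atoms: tert-butyldimethylsilyl chloride (CC(C)(C)[Si](C)(C)Cl)
Why: Standard silylation protects the acid-sensitive bis-allylic alcohol for the peroxide steps and makes ring A an electron-rich 1,4-diene.

Step 12
Reactants: 24 8β-angeloyloxy-3β-(tert-butyldimethylsilyloxy)eudesma-1,4,11(13)-trien-12,6α-olide
Product: 25 8β-angeloyloxy-5α-hydroperoxy-3β-(tert-butyldimethylsilyloxy)eudesma-1,4(15),11(13)-trien-12,6α-olide
Conditions: O2, tetraphenylporphyrin (cat.), visible light, CH2Cl2, −20 °C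
Reagents that add atoms: singlet oxygen (O=O)
Why: Schenck ene reaction: singlet oxygen should react only with the tetrasubstituted C4=C5 bond, add to C5 from the α-face (anti to the C10 methyl) and take a hydrogen from the C15 methyl (the C3 hydrogen is geminal to the silyloxy group and the conjugated ester alkenes are too electron-poor), creating the C4=C15 methylene and the tertiary 5α-hydroperoxide in one operation.

Step 13
Reactants: 25 8β-angeloyloxy-5α-hydroperoxy-3β-(tert-butyldimethylsilyloxy)eudesma-1,4(15),11(13)-trien-12,6α-olide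
Product: 27 8-angeloyloxy-5,10-epoxy-5-(4-nitrobenzoyloxy)-3-(tert-butyldimethylsilyloxy)germacra-1,4(15),11(13)-trien-12,6-olide, via perester 26 (not isolated)
Conditions: 4-O2NC6H4COCl, pyridine, CH2Cl2, 0 °C to rt
Reagents that add atoms: 4-nitrobenzoyl chloride (O=C(Cl)c1ccc(cc1)[N+](=O)[O-])
Why: Acylation of the tertiary hydroperoxide gives perester 26, whose O–O bond heterolyses with synchronous 1,2-shift of C10 from C5 to the proximal oxygen (Criegee rearrangement), and the bridged oxocarbenium/carboxylate ion pair collapses at C5 to the ketal ester. The closest known reaction is the rearrangement of trans-9-decalyl perbenzoate to 1-benzoyloxy-11-oxabicyclo[4.4.1]undecane, the same change on the same kind of ring-fusion bond. No ring is closed by cyclisation: ring A (C10, C1–C5) and ring B (C5–C10) each take up the oxygen and grow from six to seven atoms, turning the decalin into the 5,10-oxygen-bridged ten-membered carbocycle. C10 migrates with retention, so the oxygen takes the place of C5 on the quaternary centre and fixes its configuration, while C5 becomes a bridgehead whose configuration is dictated by the one-atom bridge (acyloxy group exo). The step needs migration of C10 in preference to C4 (Hock cleavage) or C6; this should be secured because C10 is tertiary and allylic, C4 is sp2 and C6 carries the electron-withdrawing lactone oxygen, and the electron-poor 4-nitrobenzoate lets the rearrangement run near room temperature under basic conditions that spare the bis-allylic silyl ether.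

Step 14
Reactants: 27 8-angeloyloxy-5,10-epoxy-5-(4-nitrobenzoyloxy)-3-(tert-butyldimethylsilyloxy)germacra-1,4(15),11(13)-trien-12,6-olide
Product: 28 8-angeloyloxy-5,10-epoxy-3-(tert-butyldimethylsilyloxy)germacra-1,4(15),11(13)-trien-12,6-olide
Conditions: Et3SiH, TMSOTf (cat.), CH2Cl2, −78 °C
Reagents that add atoms: none
Why: Lewis-acid ionisation of the ketal ester regenerates the bridged oxocarbenium ion and the silane delivers hydride to C5 (ionic reduction of a ketal ester, as in cyclic ether and C-glycoside synthesis); the bicyclic frame allows only the exo hydrogen, so C5 should form with the required configuration.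

Step 15
Reactants: 28 8-angeloyloxy-5,10-epoxy-3-(tert-butyldimethylsilyloxy)germacra-1,4(15),11(13)-trien-12,6-olide
Product: 29 8-angeloyloxy-5,10-epoxy-3-hydroxygermacra-1,4(15),11(13)-trien-12,6-olide
Conditions: HF·pyridine, pyridine, THF, 0 °C
Reagents that add atoms: none
Why: Buffered fluoride removes the silyl ether without harming the esters, the α-methylene lactone or the tertiary allylic ether.

Step 16
Reactants: 29 8-angeloyloxy-5,10-epoxy-3-hydroxygermacra-1,4(15),11(13)-trien-12,6-olide
Product: 30 CNP0335602.1 (target)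
Conditions: Dess–Martin periodinane, CH2Cl2, 0 °C to rt
Reagents that add atoms: none
Why: Dess–Martin oxidation of the bis-allylic alcohol gives the 1-en-3-one flanked by the 4(15)-methylene under neutral, non-nucleophilic conditions and completes the target.

## Compound list

1 | 7-methyl-1,4-dioxaspiro[4.5]decan-8-one (racemic) | CC1CC2(CCC1=O)OCCO2 | starting material
2 | (R)-1-phenylethylamine | C[C@@H](N)c1ccccc1 | starting material
3 | pent-1-en-3-one (ethyl vinyl ketone) | CCC(=O)C=C | starting material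
4 | N-[(R)-1-phenylethyl] imine of 1 | CC1CC2(CCC1=N[C@H](C)c1ccccc1)OCCO2 | intermediate
5 | N-[(R)-1-phenylethyl] imine of 6 (Michael adduct imine) | CCC(=O)CC[C@]1(C)CC2(CCC1=N[C@H](C)c1ccccc1)OCCO2 | intermediate
6 | (R)-7-methyl-7-(3-oxopentyl)-1,4-dioxaspiro[4.5]decan-8-one | CCC(=O)CC[C@]1(C)CC2(CCC1=O)OCCO2 | intermediate
7 | 8,8-ethylenedioxy-11,12,13-trinoreudesm-4-en-3-one (10β-methyl) | O=C1CC[C@]2(C)CC3(CCC2=C1C)OCCO3 | intermediate
8 | (R)-1,4a-dimethyl-4,4a,7,8-tetrahydronaphthalene-2,6(3H,5H)-dione (11,12,13-trinoreudesm-4-ene-3,8-dione) | O=C1CC[C@]2(C)CC(=O)CCC2=C1C | intermediate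
9 | (S)-1,4a-dimethyl-7,8-dihydronaphthalene-2,6(4aH,5H)-dione (11,12,13-trinoreudesma-1,4-diene-3,8-dione) | O=C1C=C[C@]2(C)CC(=O)CCC2=C1C | intermediate
10 | tert-butyl bromoacetate | BrCC(=O)OC(C)(C)C | starting material
11 | tert-butyl (7αH)-3,8-dioxo-13-noreudesma-1,4-dien-12-oate | O=C1C=C[C@]2(C)CC(=O)[C@@H](CC(=O)OC(C)(C)C)CC2=C1C | intermediate
12 | tert-butyl (7αH)-8β-hydroxy-3-oxo-13-noreudesma-1,4-dien-12-oate | O=C1C=C[C@]2(C)C[C@@H](O)[C@@H](CC(=O)OC(C)(C)C)CC2=C1C | intermediate
13 | tert-butyl 13-(dimethylamino)-8β-hydroxy-3-oxoeudesma-1,4-dien-12-oate (C11 epimers) | O=C1C=C[C@]2(C)C[C@@H](O)[C@@H](C(CN(C)C)C(=O)OC(C)(C)C)CC2=C1C | intermediate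
14 | N-methyl ammonium iodide of 13 | O=C1C=C[C@]2(C)C[C@@H](O)[C@@H](C(C[N+](C)(C)C)C(=O)OC(C)(C)C)CC2=C1C.[I-] | intermediate
15 | tert-butyl (7αH)-8β-hydroxy-3-oxoeudesma-1,4,11(13)-trien-12-oate | O=C1C=C[C@]2(C)C[C@@H](O)[C@@H](C(=C)C(=O)OC(C)(C)C)CC2=C1C | intermediate
16 | angelic acid, (Z)-2-methylbut-2-enoic acid | C/C=C(/C)C(=O)O | starting material
17 | angelic 2,4,6-trichlorobenzoic anhydride | C/C=C(/C)C(=O)OC(=O)c1c(Cl)cc(Cl)cc1Cl | intermediate
18 | tert-butyl (7αH)-8β-angeloyloxy-3-oxoeudesma-1,4,11(13)-trien-12-oate | O=C1C=C[C@]2(C)C[C@@H](OC(=O)/C(C)=C\C)[C@@H](C(=C)C(=O)OC(C)(C)C)CC2=C1C | intermediate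
19 | tert-butyl 8β-angeloyloxy-3-(tert-butyldimethylsilyloxy)eudesma-1,3,5,11(13)-tetraen-12-oate | CC1=C(O[Si](C)(C)C(C)(C)C)C=C[C@]2(C)C[C@@H](OC(=O)/C(C)=C\C)[C@@H](C(=C)C(=O)OC(C)(C)C)C=C12 | intermediate
20 | tert-butyl (7αH)-8β-angeloyloxy-6α-hydroxy-3-oxoeudesma-1,4,11(13)-trien-12-oate | O=C1C=C[C@]2(C)C[C@@H](OC(=O)/C(C)=C\C)[C@@H](C(=C)C(=O)OC(C)(C)C)[C@H](O)C2=C1C | intermediate
21 | (7αH)-8β-angeloyloxy-6α-hydroxy-3-oxoeudesma-1,4,11(13)-trien-12-oic acid | O=C1C=C[C@]2(C)C[C@@H](OC(=O)/C(C)=C\C)[C@@H](C(=C)C(=O)O)[C@H](O)C2=C1C | intermediate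
22 | 8β-angeloyloxy-3-oxoeudesma-1,4,11(13)-trien-12,6α-olide (6βH,7αH) | C=C1C(=O)O[C@H]2[C@H]1[C@H](OC(=O)/C(C)=C\C)C[C@@]3(C)C=CC(=O)C(C)=C23 | intermediate
23 | 8β-angeloyloxy-3β-hydroxyeudesma-1,4,11(13)-trien-12,6α-olide | C=C1C(=O)O[C@H]2[C@H]1[C@H](OC(=O)/C(C)=C\C)C[C@@]3(C)C=C[C@H](O)C(C)=C23 | intermediate
24 | 8β-angeloyloxy-3β-(tert-butyldimethylsilyloxy)eudesma-1,4,11(13)-trien-12,6α-olide | C=C1C(=O)O[C@H]2[C@H]1[C@H](OC(=O)/C(C)=C\C)C[C@@]3(C)C=C[C@H](O[Si](C)(C)C(C)(C)C)C(C)=C23 | intermediate
25 | 8β-angeloyloxy-5α-hydroperoxy-3β-(tert-butyldimethylsilyloxy)eudesma-1,4(15),11(13)-trien-12,6α-olide | C=C1C(=O)O[C@H]2[C@H]1[C@H](OC(=O)/C(C)=C\C)C[C@@]3(C)C=C[C@H](O[Si](C)(C)C(C)(C)C)C(=C)[C@]23OO | intermediate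
26 | O-(4-nitrobenzoyl) perester of 25 | C=C1C(=O)O[C@H]2[C@H]1[C@H](OC(=O)/C(C)=C\C)C[C@@]3(C)C=C[C@H](O[Si](C)(C)C(C)(C)C)C(=C)[C@]23OOC(=O)c4ccc(cc4)[N+](=O)[O-] | intermediate
27 | 8-angeloyloxy-5,10-epoxy-5-(4-nitrobenzoyloxy)-3-(tert-butyldimethylsilyloxy)germacra-1,4(15),11(13)-trien-12,6-olide (11-oxabicyclo[4.4.1]undecane core, acyloxy exo on C5) | C=C1C(=O)O[C@H]2[C@H]1[C@H](OC(=O)/C(C)=C\C)C[C@@]3(C)C=C[C@H](O[Si](C)(C)C(C)(C)C)C(=C)[C@]2(OC(=O)c4ccc(cc4)[N+](=O)[O-])O3 | intermediate
28 | 8-angeloyloxy-5,10-epoxy-3-(tert-butyldimethylsilyloxy)germacra-1,4(15),11(13)-trien-12,6-olide (5-H exo) | C=C1C(=O)O[C@H]2[C@H]1[C@H](OC(=O)/C(C)=C\C)C[C@@]3(C)C=C[C@H](O[Si](C)(C)C(C)(C)C)C(=C)[C@@H]2O3 | intermediate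
29 | 8-angeloyloxy-5,10-epoxy-3-hydroxygermacra-1,4(15),11(13)-trien-12,6-olide | C=C1C(=O)O[C@H]2[C@H]1[C@H](OC(=O)/C(C)=C\C)C[C@@]3(C)C=C[C@H](O)C(=C)[C@@H]2O3 | intermediate
30 | CNP0335602.1 | C=C1C(=O)O[C@H]2[C@H]1[C@H](OC(=O)/C(C)=C\C)C[C@@]1(C)C=CC(=O)C(=C)[C@@H]2O1 | target

## Step count and risks

Total step count: 16. Longest linear sequence: 16 steps (1 → 30).

**Step 13 (most likely to fail).** The perester may ionise with migration of the vinyl carbon C4 (Hock-type cleavage of ring A), or isomerise by allylic acyloxy shift, instead of migrating C10. The fallback inserts the oxygen by a radical route and sets out from 25. Reduction with PPh3 (CH2Cl2, 0 °C) gives the tertiary allylic alcohol 8β-angeloyloxy-5α-hydroxy-3β-(tert-butyldimethylsilyloxy)eudesma-1,4(15),11(13)-trien-12,6α-olide F1. Irradiation with PhI(OAc)2 and I2 (cyclohexane, visible light) generates the C5 alkoxy radical, which should undergo β-scission of the C5–C10 bond to the tertiary allylic C10 radical. Oxidation of this radical through the iodide to the cation, and capture by the new C5 carbonyl oxygen and acetate, gives the bridged ketal acetate F2. Reduction of F2 under the conditions of step 14 comes back to the route at 28.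

**Step 14.** The Lewis acid may ionise the doubly allylic silyl ether at C3 or the tertiary allylic C10–O bond in competition with the ketal ester. The fallback changes the order of the last operations so that the reduction is run on the enone, where both competing ionisations are switched off. It sets out from 27: HF·pyridine gives the C3 alcohol 8-angeloyloxy-5,10-epoxy-3-hydroxy-5-(4-nitrobenzoyloxy)germacra-1,4(15),11(13)-trien-12,6-olide F3. Dess–Martin oxidation gives the 3-ketone F4. Et3SiH with catalytic TMSOTf then reduces the ketal ester of F4 and comes back to the route at 30.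

**Step 8.** The peracid may attack the trienol ether from the β-face (the stereoelectronically preferred axial direction), giving the 6β-alcohol, which acid would close to the cis lactone. The fallback uses β-face attack with inversion and sets out from 18. The same trienol silyl ether is brominated with N-bromosuccinimide to tert-butyl 8β-angeloyloxy-6β-bromo-3-oxoeudesma-1,4,11(13)-trien-12-oate F5. CF3CO2H cleaves the ester to the bromo acid F6. NaHCO3 in DMF closes the lactone by intramolecular carboxylate SN2 displacement with inversion at C6 and comes back to the route at 22.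

Further compounds
F1 | step 13 | 8β-angeloyloxy-5α-hydroxy-3β-(tert-butyldimethylsilyloxy)eudesma-1,4(15),11(13)-trien-12,6α-olide | C=C1C(=O)O[C@H]2[C@H]1[C@H](OC(=O)/C(C)=C\C)C[C@@]3(C)C=C[C@H](O[Si](C)(C)C(C)(C)C)C(=C)[C@]23O
F2 | step 13 | 5-acetoxy-8-angeloyloxy-5,10-epoxy-3-(tert-butyldimethylsilyloxy)germacra-1,4(15),11(13)-trien-12,6-olide | C=C1C(=O)O[C@H]2[C@H]1[C@H](OC(=O)/C(C)=C\C)C[C@@]3(C)C=C[C@H](O[Si](C)(C)C(C)(C)C)C(=C)[C@]2(OC(C)=O)O3
F3 | step 14 | 8-angeloyloxy-5,10-epoxy-3-hydroxy-5-(4-nitrobenzoyloxy)germacra-1,4(15),11(13)-trien-12,6-olide | C=C1C(=O)O[C@H]2[C@H]1[C@H](OC(=O)/C(C)=C\C)C[C@@]3(C)C=C[C@H](O)C(=C)[C@]2(OC(=O)c4ccc(cc4)[N+](=O)[O-])O3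
F4 | step 14 | 8-angeloyloxy-5,10-epoxy-5-(4-nitrobenzoyloxy)-3-oxogermacra-1,4(15),11(13)-trien-12,6-olide | C=C1C(=O)O[C@H]2[C@H]1[C@H](OC(=O)/C(C)=C\C)C[C@@]3(C)C=CC(=O)C(=C)[C@]2(OC(=O)c4ccc(cc4)[N+](=O)[O-])O3
F5 | step 8 | tert-butyl (7αH)-8β-angeloyloxy-6β-bromo-3-oxoeudesma-1,4,11(13)-trien-12-oate | O=C1C=C[C@]2(C)C[C@@H](OC(=O)/C(C)=C\C)[C@@H](C(=C)C(=O)OC(C)(C)C)[C@@H](Br)C2=C1C
F6 | step 8 | (7αH)-8β-angeloyloxy-6β-bromo-3-oxoeudesma-1,4,11(13)-trien-12-oic acid | O=C1C=C[C@]2(C)C[C@@H](OC(=O)/C(C)=C\C)[C@@H](C(=C)C(=O)O)[C@@H](Br)C2=C1C
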